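The eight-membered ring is numbered C1 (side-chain carbon), C2/C3 (butenolide β/α carbons), C4/C5 (cyclopropane CH), C6 (CHMe), C7 (CH2) and C8 (carbinol); C9 is the lactone carbonyl. Because C3 and C7 are 1,5-related, C9 sits on C3 and C7 adjoins oxygenated C8, a temporary C7–C9 bond folds the ring into a cyclopropane-fused bicyclo[3.3.1]nonane-2,9-dione. One enamine/acid-chloride annulation forms C3–C2 and C7–C8 and closes that six-membered bridging ring, joining a pulegone-derived methylbicyclo[4.1.0]heptan-3-one enamine with an alkylidene acid chloride that carries the side-chain stereocentre. Retro-Claisen scission of C9–C7 then unveils the cyclooctanone ester; reduction, lactonisation, desaturation and acetylation finish.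

Key step: step 18

Remark on the chemistry: ring atoms keep the numbering C1–C9 throughout. The temporary centre C2 is drawn as a chair aza-Cope array predicts from the E acid chloride (lactone CH2 on the same side as the C9 bridge, hence a cis-fused saturated lactone later). Its epimer would converge on the same butenolide.

**Ketone fragment**

Step 1
Reactants: 1 (R)-pulegone
Product: 2 pulegone oxide, (6R)-2,2,6-trimethyl-1-oxaspiro[2.5]octan-4-one (both epimers at the spiro carbon)
Conditions: 30% H2O2, NaOH (aq), MeOH, 0 °C → rt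
Reagents that add atoms: hydrogen peroxide, OO
Why: Weitz–Scheffer nucleophilic epoxidation of the electron-poor enone should proceed cleanly, and the epoxide configuration is irrelevant because that carbon is flattened again in step 3.

Step 2
Reactants: 2 pulegone oxide
Product: 3 (5R)-5-methyl-2-(phenylsulfanyl)cyclohexan-1-one (both C2 epimers)
Conditions: PhSNa, THF, reflux; NH4Cl (aq)
Reagents that add atoms: sodium benzenethiolate, [Na+].[S-]c1ccccc1
Why: Thiolate opening of the α,β-epoxy ketone at the α-carbon gives a β-alkoxide that should undergo retro-aldol loss of acetone, leaving the α-sulfenyl ketone.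

Step 3
Reactants: 3 (5R)-5-methyl-2-(phenylsulfanyl)cyclohexan-1-one
Product: 5 (R)-5-methylcyclohex-2-en-1-one, via sulfoxide 4 (not isolated)
Conditions: mCPBA, CH2Cl2, −78 °C; then CaCO3, toluene, 110 °C
Reagents that add atoms: none
Why: Sulfide oxidation followed by thermal sulfoxide syn-elimination can only place the alkene between C2 and C3 of the ketone, and the remote methyl centre is untouched.

Step 4
Reactants: 5 (R)-5-methylcyclohex-2-en-1-one
Product: 6 (S)-9-methyl-1,4-dioxaspiro[4.5]dec-7-ene
Conditions: HOCH2CH2OH, p-TsOH (cat.), benzene, reflux, azeotropic removal of water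
Reagents that add atoms: ethylene glycol, OCCO
Why: Acid-catalysed ketalisation of a cyclohex-2-enone passes through the dienol ether and should settle on the deconjugated β,γ-unsaturated dioxolane, which places the alkene at the future C4=C5 (the descriptor changes only through priorities).

Step 5
Reactants: 6 (S)-9-methyl-1,4-dioxaspiro[4.5]dec-7-ene
Product: 7 (1S,5S,6R)-5-methylspiro[bicyclo[4.1.0]heptane-3,2′-[1,3]dioxolane] (methyl trans to the cyclopropane CH2)
Conditions: Et2Zn, CH2I2, CH2Cl2, 0 °C → rt
Reagents that add atoms: diiodomethane, ICI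
Why: Simmons–Smith cyclopropanation (diethylzinc variant) should occur on the face opposite the allylic methyl, because with that methyl pseudoequatorial the axial dioxolane oxygen delivers the zinc carbenoid to the face carrying the allylic hydrogen; this sets C4 and C5.

Step 6
Reactants: 7 cyclopropyl ketal
Product: 8 (1S,5S,6R)-5-methylbicyclo[4.1.0]heptan-3-one (methyl trans to the cyclopropane CH2)
Conditions: 1 M HCl, THF, rt
Reagents that add atoms: water, O
Why: Mild acidic ketal hydrolysis should free the ketone without touching the cyclopropane, which is not conjugated with any cation-stabilising group.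

**Acid chloride fragment**

Step 7
Reactants: 9 5-bromo-2-methylpent-2-ene; 10 diethyl malonate (excess)
Product: 11 diethyl 2-(4-methylpent-3-en-1-yl)propanedioate
Conditions: NaH, THF/DMF, 0 → 60 °C
Reagents that add atoms: none
Why: Malonic ester alkylation of a primary bromide is reliable, and excess malonate suppresses dialkylation.

Step 8
Reactants: 11 alkylated malonate
Product: 13 6-methylhept-5-enoic acid, via malonic acid 12 (not isolated)
Conditions: KOH, EtOH/H2O, reflux; 1 M HCl, 0 °C; then pyridine, 115 °C
Reagents that add atoms: potassium hydroxide, [K+].[OH-]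
Why: Saponification followed by decarboxylation of the malonic acid in hot pyridine avoids the strongly acidic heating that could lactonise onto the trisubstituted alkene.

Step 9
Reactants: 13 6-methylhept-5-enoic acid; 14 (R)-4-benzyloxazolidin-2-one
Product: 16 (R)-4-benzyl-3-(6-methylhept-5-enoyl)oxazolidin-2-one, via mixed pivalic anhydride 15 (not isolated)
Conditions: t-BuCOCl, Et3N, THF, −20 °C; then 14, LiCl, rt
Reagents that add atoms: none
Why: N-acylation of the oxazolidinone by the mixed anhydride (LiCl/Et3N activation) is a standard one-flask imide synthesis, with attack at the unhindered acyl carbon.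

Step 10
Reactants: 16 acyl oxazolidinone; 17 tert-butyl bromoacetate
Product: 18 tert-butyl (3S)-3-[(4R)-4-benzyl-2-oxooxazolidine-3-carbonyl]-7-methyloct-6-enoate
Conditions: NaN(SiMe3)2, THF, −78 °C; then 17, −78 → −40 °C
Reagents that add atoms: none
Why: Evans alkylation, in which the chelated Z sodium enolate is attacked on the face opposite the benzyl group; with the (R)-auxiliary this gives the 3S side-chain centre required by the target.

Step 11
Reactants: 18 alkylated imide
Product: 19 tert-butyl (3S)-3-(hydroxymethyl)-7-methyloct-6-enoate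
Conditions: LiBH4, MeOH (1 equiv), Et2O, 0 °C
Reagents that add atoms: none
Why: LiBH4 reduces the activated imide carbonyl chemoselectively, releasing the auxiliary and leaving the hindered tert-butyl ester and the stereocentre intact.

Step 12
Reactants: 19 hydroxy ester
Product: 20 tert-butyl (3S)-3-[(tert-butyldiphenylsilyloxy)methyl]-7-methyloct-6-enoate
Conditions: TBDPSCl, imidazole, DMF, rt
Reagents that add atoms: tert-butyl(chloro)diphenylsilane, CC(C)(C)[Si](Cl)(c1ccccc1)c1ccccc1
Why: Standard silylation of a primary alcohol gives a robust ether that should last until the final deprotection.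

Step 13
Reactants: 20 silyl ether ester; 21 (tert-butyldimethylsilyloxy)acetaldehyde
Product: 22 tert-butyl 2-[(2S)-1-(tert-butyldiphenylsilyloxy)-6-methylhept-5-en-2-yl]-4-(tert-butyldimethylsilyloxy)-3-hydroxybutanoate (diastereomers at C2 and C3)
Conditions: LiN(i-Pr)2, THF, −78 °C; then 21
Reagents that add atoms: none
Why: Aldol addition of the tert-butyl ester lithium enolate to the unhindered aldehyde introduces C2 and the lactone CH2, and the new centres need no control because both are removed in the next step.

Step 14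
Reactants: 22 aldol adduct
Product: 24 tert-butyl (2E)-2-[(2S)-1-(tert-butyldiphenylsilyloxy)-6-methylhept-5-en-2-yl]-4-(tert-butyldimethylsilyloxy)but-2-enoate, via mesylate 23 (not isolated)
Conditions: MsCl, Et3N, CH2Cl2, 0 °C; then DBU, rt
Reagents that add atoms: none
Why: Mesylation and E1cB elimination should give the conjugated ester, mainly as the E isomer with the CH2OTBS group trans to the ester; the geometry only affects the temporary C2 centre.

Step 15
Reactants: 24 alkylidene tert-butyl ester
Product: 26 (2E)-2-[(2S)-1-(tert-butyldiphenylsilyloxy)-6-methylhept-5-en-2-yl]-4-(tert-butyldimethylsilyloxy)but-2-enoic acid, via trimethylsilyl ester 25 (not isolated)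
Conditions: Me3SiOSO2CF3, 2,6-lutidine, CH2Cl2, 0 °C; pH 7 buffer
Reagents that add atoms: none
Why: Silyl-triflate-mediated cleavage of the tert-butyl ester (loss of 2-methylpropene from the O-silylated ester) under buffered conditions should spare both silyl ethers and the alkenes.

Step 16
Reactants: 26 alkylidene acid
Product: 27 corresponding (2E)-acid chloride (fragment 2)
Conditions: 1-chloro-N,N,2-trimethylprop-1-en-1-amine, CH2Cl2, 0 °C → rt; used crude
Reagents that add atoms: 1-chloro-N,N,2-trimethylprop-1-en-1-amine, CC(C)=C(Cl)N(C)C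
Why: Acid chloride formation with the α-chloroenamine is neutral (no HCl is released), so the acid-labile silyl ethers should survive.

**Union and endgame**

Step 17
Reactants: 8 cyclopropyl ketone
Product: 28 1-(5-methylbicyclo[4.1.0]hept-2-en-3-yl)pyrrolidine (double bond C9=C3, toward the cyclopropane; ring stereocentres as in 8)
Conditions: pyrrolidine, p-TsOH (cat.), benzene, reflux, azeotropic removal of water; used crude
Reagents that add atoms: pyrrolidine, C1CCNC1
Why: Enamine condensation under equilibrating conditions should favour the double bond toward C3, because that isomer keeps a half-chair ring and avoids a double bond next to the methyl-bearing C6.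

Step 18
Reactants: 28 enamine; 27 acid chloride
Product: 32 cyclopropane-fused bicyclo[3.3.1]nonane-2,9-dione with ketones at C8 and C9 (C2–C1–C8 bridge anti to the cyclopropane CH2; C1 side chain exo; CH2OTBS on C2 syn to the C9 bridge; C6 methyl equatorial), via N-acyl enammonium chloride 29 (not isolated), via ketene–iminium chloride 30 (not isolated), via bicyclic iminium chloride 31 (not isolated)
Conditions: toluene, −20 → 80 °C; then NaOAc/AcOH (aq), rt; then Et3N, CH2Cl2, rt
Reagents that add atoms: water, O
Why: The enamine nitrogen is acylated by 27, and the N-acyl enammonium ion 29 undergoes a chair 3-aza-Cope shift that joins C3 to C2 on the face of C3 away from the cyclopropane CH2 and releases the ketene–iminium 30; proton loss from C7 then gives an enamine whose C7 attacks the sp ketene carbon C8, and water frees the C9 ketone from iminium 31. The closest known reaction type is the α,α′-annulation of cyclohexanone enamines with acryloyl or crotonoyl chlorides to bicyclo[3.3.1]nonane-2,9-diones. The one new ring, the six-membered C3–C2–C1–C8–C7–C9 ring, is closed by a 6-exo-dig attack on the ketene (C=O exocyclic), which is easy because the C3–C2 and C7–C8 bonds are 1,3-diaxial on the cyclohexane chair. C3 is controlled by the cyclopropane CH2 on neighbouring C4, C7 is forced cis to it by the bridge, temporary C2 follows from the chair array and the E alkene, and C1 is set thermodynamically by Et3N, the exo (equatorial) side chain avoiding the endo hydrogen on C5. The selectivity needed is first bond formation at C3 and not at C7, which rests on the enamine double bond of 28 lying toward the cyclopropane and away from the C6 methyl.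

Step 19
Reactants: 32 bicyclic dione
Product: 34 methyl ester of the bicyclo[6.1.0]nonanone (C8 ketone; CO2Me on C3; C7 now CH2), via sodium enolate 33 (not isolated)
Conditions: NaOMe (1.0 equiv), THF, −20 → 0 °C; AcOH, −78 °C
Reagents that add atoms: sodium methoxide, [Na+].[O-]C
Why: Retro-Claisen fragmentation, in which methoxide adds to the strained, non-enolisable bridging C9 ketone and the adduct breaks the C9–C7 bond (the only one β to the C8 carbonyl) to give the C7=C8 enolate; one equivalent of base and a cold acidic quench should leave C1 unepimerised.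

Step 20
Reactants: 34 keto ester
Product: 35 C8 alcohol (hydroxyl cis to the C1 side chain; methyl ester retained)
Conditions: LiBH(s-Bu)3, THF, −78 °C; AcOH, −78 °C
Reagents that add atoms: none
Why: Bulky hydride reduction should deliver hydride to C8 from the face opposite the branched C1 substituent, giving the cis alcohol required by the target, and the cold quench prevents the alkoxide from attacking the ester across the ring.

Step 21
Reactants: 35 hydroxy ester
Product: 36 C8 tert-butyldimethylsilyl ether
Conditions: t-BuMe2SiOSO2CF3, 2,6-lutidine, CH2Cl2, −78 → 0 °C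
Reagents that add atoms: tert-butyldimethylsilyl trifluoromethanesulfonate, CC(C)(C)[Si](C)(C)OS(=O)(=O)C(F)(F)F
Why: Silyl triflate silylation copes with the hindered secondary alcohol and masks it for the enolate chemistry that follows.

Step 22
Reactants: 36 bis(tert-butyldimethylsilyl) ether ester
Product: 38 cis-fused saturated γ-lactone (C9 carbonyl; O–CH2 on C2; C8 silyl ether), via hydroxy ester 37 (not isolated)
Conditions: camphorsulfonic acid (cat.), MeOH/CH2Cl2, 0 °C; then toluene, 50 °C
Reagents that add atoms: none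
Why: Acidic methanolysis removes the primary tert-butyldimethylsilyl ether much faster than the hindered secondary one or the tert-butyldiphenylsilyl ether, and the freed alcohol, cis to the ester on the adjacent carbon, should lactonise under the same acid catalysis.

Step 23
Reactants: 38 lactone
Product: 39 α-(phenylselanyl) lactone (selenium on C3, cis to the C2 hydrogen)
Conditions: LiN(i-Pr)2, THF, −78 °C; then PhSeBr (1.05 equiv), −78 °C
Reagents that add atoms: benzeneselenenyl bromide, Br[Se]c1ccccc1
Why: Selenenylation of the lactone enolate should occur on the convex face of the cis-fused bicycle, syn to the C2 hydrogen, and the cold, near-stoichiometric electrophile is consumed by the enolate before it can add to the side-chain alkene.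

Step 24
Reactants: 39 selenide
Product: 41 butenolide with C2=C3 (both silyl ethers retained), via selenoxide 40 (not isolated)
Conditions: NaIO4, NaHCO3, THF/MeOH/H2O, 0 °C → rt
Reagents that add atoms: none
Why: Selenoxide syn-elimination takes the cis C2 hydrogen rather than the cyclopropyl C4 hydrogen (which would give a strained alkylidenecyclopropane), and periodate oxidises selenium without epoxidising the trisubstituted alkene.

Step 25
Reactants: 41 bis-silyl butenolide
Product: 42 diol (free primary side-chain alcohol and C8 alcohol)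
Conditions: HF·pyridine, pyridine, THF, 0 °C → rt
Reagents that add atoms: none
Why: Buffered fluoride desilylation removes both silyl ethers under slightly acidic conditions that should not deprotonate the butenolide γ-position at C1.

Step 26
Reactants: 42 diol
Product: 43 target CNP0267808.2
Conditions: AcCl (1.1 equiv), 2,4,6-collidine, CH2Cl2, −78 °C
Reagents that add atoms: acetyl chloride, CC(Cl)=O
Why: Acylation with acetyl chloride and a hindered pyridine base at low temperature is selective for the primary alcohol over the hindered secondary C8 alcohol flanked by the branched C1 substituent.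

**Compound list**

1 | (R)-pulegone | C[C@@H]1CCC(=C(C)C)C(=O)C1 | starting material
2 | pulegone oxide (epimers at the spiro carbon) | C[C@@H]1CCC2(OC2(C)C)C(=O)C1 | intermediate
3 | (5R)-5-methyl-2-(phenylsulfanyl)cyclohexan-1-one (C2 epimers) | C[C@@H]1CCC(Sc2ccccc2)C(=O)C1 | intermediate
4 | (5R)-5-methyl-2-(phenylsulfinyl)cyclohexan-1-one (stereoisomer mixture) | C[C@@H]1CCC(S(=O)c2ccccc2)C(=O)C1 | intermediate (not isolated)
5 | (R)-5-methylcyclohex-2-en-1-one | O=C1C=CC[C@@H](C)C1 | intermediate
6 | (S)-9-methyl-1,4-dioxaspiro[4.5]dec-7-ene | C[C@@H]1C=CCC2(C1)OCCO2 | intermediate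
7 | (1S,5S,6R)-5-methylspiro[bicyclo[4.1.0]heptane-3,2′-[1,3]dioxolane] | C13(OCCO3)C[C@@H]2C[C@@H]2[C@@H](C)C1 | intermediate
8 | (1S,5S,6R)-5-methylbicyclo[4.1.0]heptan-3-one | O=C1C[C@@H]2C[C@@H]2[C@@H](C)C1 | intermediate
9 | 5-bromo-2-methylpent-2-ene | CC(C)=CCCBr | starting material
10 | diethyl malonate | CCOC(=O)CC(=O)OCC | starting material
11 | diethyl 2-(4-methylpent-3-en-1-yl)propanedioate | CCOC(=O)C(CCC=C(C)C)C(=O)OCC | intermediate
12 | 2-(4-methylpent-3-en-1-yl)propanedioic acid | OC(=O)C(CCC=C(C)C)C(=O)O | intermediate (not isolated)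
13 | 6-methylhept-5-enoic acid | CC(C)=CCCCC(=O)O | intermediate
14 | (R)-4-benzyloxazolidin-2-one | O=C1OC[C@@H](Cc2ccccc2)N1 | starting material
15 | 6-methylhept-5-enoic pivalic anhydride | CC(C)=CCCCC(=O)OC(=O)C(C)(C)C | intermediate (not isolated)
16 | (R)-4-benzyl-3-(6-methylhept-5-enoyl)oxazolidin-2-one | O=C1OC[C@@H](Cc2ccccc2)N1C(=O)CCCC=C(C)C | intermediate
17 | tert-butyl bromoacetate | CC(C)(C)OC(=O)CBr | starting material
18 | tert-butyl (3S)-3-[(4R)-4-benzyl-2-oxooxazolidine-3-carbonyl]-7-methyloct-6-enoate | O=C1OC[C@@H](Cc2ccccc2)N1C(=O)[C@@H](CCC=C(C)C)CC(=O)OC(C)(C)C | intermediate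
19 | tert-butyl (3S)-3-(hydroxymethyl)-7-methyloct-6-enoate | OC[C@@H](CCC=C(C)C)CC(=O)OC(C)(C)C | intermediate
20 | tert-butyl (3S)-3-[(tert-butyldiphenylsilyloxy)methyl]-7-methyloct-6-enoate | CC(C)(C)[Si](c1ccccc1)(c1ccccc1)OC[C@@H](CCC=C(C)C)CC(=O)OC(C)(C)C | intermediate
21 | (tert-butyldimethylsilyloxy)acetaldehyde | CC(C)(C)[Si](C)(C)OCC=O | starting material
22 | aldol adduct (diastereomers at the two new centres) | CC(C)(C)[Si](c1ccccc1)(c1ccccc1)OC[C@@H](CCC=C(C)C)C(C(=O)OC(C)(C)C)C(O)CO[Si](C)(C)C(C)(C)C | intermediate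
23 | mesylate of 22 | CC(C)(C)[Si](c1ccccc1)(c1ccccc1)OC[C@@H](CCC=C(C)C)C(C(=O)OC(C)(C)C)C(OS(C)(=O)=O)CO[Si](C)(C)C(C)(C)C | intermediate (not isolated)
24 | (E)-alkylidene tert-butyl ester | CC(C)(C)[Si](c1ccccc1)(c1ccccc1)OC[C@@H](CCC=C(C)C)/C(C(=O)OC(C)(C)C)=C\CO[Si](C)(C)C(C)(C)C | intermediate
25 | trimethylsilyl ester of 26 | CC(C)(C)[Si](c1ccccc1)(c1ccccc1)OC[C@@H](CCC=C(C)C)/C(C(=O)O[Si](C)(C)C)=C\CO[Si](C)(C)C(C)(C)C | intermediate (not isolated)
26 | (E)-alkylidene acid | CC(C)(C)[Si](c1ccccc1)(c1ccccc1)OC[C@@H](CCC=C(C)C)/C(C(=O)O)=C\CO[Si](C)(C)C(C)(C)C | intermediate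
27 | (E)-alkylidene acid chloride (fragment 2) | CC(C)(C)[Si](c1ccccc1)(c1ccccc1)OC[C@@H](CCC=C(C)C)/C(C(=O)Cl)=C\CO[Si](C)(C)C(C)(C)C | intermediate
28 | pyrrolidine enamine of 8 (C9=C3) | C1(N3CCCC3)=C[C@@H]2C[C@@H]2[C@@H](C)C1 | intermediate
29 | N-acyl enammonium chloride | CC(C)(C)[Si](c1ccccc1)(c1ccccc1)OC[C@@H](CCC=C(C)C)/C(C(=O)[N+]2(CCCC2)C2=C[C@@H]3C[C@@H]3[C@@H](C)C2)=C\CO[Si](C)(C)C(C)(C)C.[Cl-] | intermediate (not isolated)
30 | ketene–iminium chloride (C3–C2 bond formed) | CC(C)(C)[Si](c1ccccc1)(c1ccccc1)OC[C@@H](CCC=C(C)C)C(=C=O)[C@H](CO[Si](C)(C)C(C)(C)C)[C@H]1[C@@H]2C[C@@H]2[C@@H](C)CC1=[N+]1CCCC1.[Cl-] | intermediate (not isolated)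
31 | bicyclic C9 iminium chloride (C1 epimers) | CC(C)(C)[Si](c1ccccc1)(c1ccccc1)OC[C@@H](CCC=C(C)C)C1[C@H](CO[Si](C)(C)C(C)(C)C)[C@H]3[C@@H]2C[C@@H]2[C@@H](C)[C@H](C3=[N+]4CCCC4)C1=O.[Cl-] | intermediate (not isolated)
32 | cyclopropane-fused bicyclo[3.3.1]nonane-2,9-dione, C1 side chain exo | CC(C)(C)[Si](c1ccccc1)(c1ccccc1)OC[C@@H](CCC=C(C)C)[C@@H]1[C@H](CO[Si](C)(C)C(C)(C)C)[C@H]3[C@@H]2C[C@@H]2[C@@H](C)[C@H](C3=O)C1=O | intermediate
33 | sodium C7=C8 enolate of 34 | CC(C)(C)[Si](c1ccccc1)(c1ccccc1)OC[C@@H](CCC=C(C)C)[C@@H]1[C@H](CO[Si](C)(C)C(C)(C)C)[C@H](C(=O)OC)[C@@H]2C[C@@H]2[C@@H](C)C=C1[O-].[Na+] | intermediate (not isolated)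
34 | bicyclo[6.1.0]nonanone methyl ester (C8 ketone, C3 ester) | CC(C)(C)[Si](c1ccccc1)(c1ccccc1)OC[C@@H](CCC=C(C)C)[C@@H]1[C@H](CO[Si](C)(C)C(C)(C)C)[C@H](C(=O)OC)[C@@H]2C[C@@H]2[C@@H](C)CC1=O | intermediate
35 | C8 alcohol | CC(C)(C)[Si](c1ccccc1)(c1ccccc1)OC[C@@H](CCC=C(C)C)[C@@H]1[C@H](CO[Si](C)(C)C(C)(C)C)[C@H](C(=O)OC)[C@@H]2C[C@@H]2[C@@H](C)C[C@@H]1O | intermediate
36 | C8 silyl ether | CC(C)(C)[Si](c1ccccc1)(c1ccccc1)OC[C@@H](CCC=C(C)C)[C@@H]1[C@H](CO[Si](C)(C)C(C)(C)C)[C@H](C(=O)OC)[C@@H]2C[C@@H]2[C@@H](C)C[C@@H]1O[Si](C)(C)C(C)(C)C | intermediate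
37 | γ-hydroxy methyl ester | CC(C)(C)[Si](c1ccccc1)(c1ccccc1)OC[C@@H](CCC=C(C)C)[C@@H]1[C@H](CO)[C@H](C(=O)OC)[C@@H]2C[C@@H]2[C@@H](C)C[C@@H]1O[Si](C)(C)C(C)(C)C | intermediate (not isolated)
38 | cis-fused saturated γ-lactone with C8 silyl ether | CC(C)(C)[Si](c1ccccc1)(c1ccccc1)OC[C@@H](CCC=C(C)C)[C@@H]1[C@H]2[C@H](C(=O)OC2)[C@@H]3C[C@@H]3[C@@H](C)C[C@@H]1O[Si](C)(C)C(C)(C)C | intermediate
39 | α-(phenylselanyl) lactone | CC(C)(C)[Si](c1ccccc1)(c1ccccc1)OC[C@@H](CCC=C(C)C)[C@@H]1[C@H]2[C@]([Se]c4ccccc4)(C(=O)OC2)[C@@H]3C[C@@H]3[C@@H](C)C[C@@H]1O[Si](C)(C)C(C)(C)C | intermediate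
40 | selenoxide of 39 (epimers at selenium) | CC(C)(C)[Si](c1ccccc1)(c1ccccc1)OC[C@@H](CCC=C(C)C)[C@@H]1[C@H]2[C@]([Se](=O)c4ccccc4)(C(=O)OC2)[C@@H]3C[C@@H]3[C@@H](C)C[C@@H]1O[Si](C)(C)C(C)(C)C | intermediate (not isolated)
41 | bis-silyl butenolide | CC(C)(C)[Si](c1ccccc1)(c1ccccc1)OC[C@@H](CCC=C(C)C)[C@@H]1C2=C(C(=O)OC2)[C@@H]3C[C@@H]3[C@@H](C)C[C@@H]1O[Si](C)(C)C(C)(C)C | intermediate
42 | butenolide diol | OC[C@@H](CCC=C(C)C)[C@@H]1C2=C(C(=O)OC2)[C@@H]2C[C@@H]2[C@@H](C)C[C@@H]1O | intermediate
43 | CNP0267808.2 | CC(=O)OC[C@@H](CCC=C(C)C)[C@@H]1C2=C(C(=O)OC2)[C@@H]2C[C@@H]2[C@@H](C)C[C@@H]1O | target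

**Step count**

Total: 26 steps. Longest linear sequence: 19 steps (steps 7–16, then 18–26); the ketone branch (steps 1–6 and 17) is shorter.

**Steps most likely to fail**

Step 18. The enamine double bond may lie partly toward C7, so that the first bond forms at the wrong α-carbon or on the cyclopropane face, and the sigmatropic step may be slow with this hindered, trisubstituted acyl alkene. The fallback removes the dependence on an equilibrium enamine mixture. It sets out from enone 5, which with Tf2O and 2,6-di-tert-butyl-4-methylpyridine in CH2Cl2 should give the linear dienyl triflate (S)-5-methylcyclohexa-1,3-dien-1-yl trifluoromethanesulfonate F1. Simmons–Smith cyclopropanation (Et2Zn, CH2I2) of its electron-richer distal alkene, anti to the methyl group, should give the cyclopropyl vinyl triflate 5-methylbicyclo[4.1.0]hept-2-en-3-yl trifluoromethanesulfonate F2. Buchwald–Hartwig coupling of F2 with pyrrolidine (Pd(OAc)2, 2,2′-bis(diphenylphosphino)-1,1′-binaphthyl, Cs2CO3, toluene, 80 °C) returns to the route at enamine 28, now as one regioisomer. It is then N-acylated by 27 at low temperature, before any acid is present that could move the double bond.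

Step 19. Methoxide may approach the flanked C9 carbonyl slowly, may attack C8 instead, or the enolate may equilibrate and scramble C1. The fallback delivers the nucleophile from within the molecule. It sets out from dione 32: HF·pyridine in pyridine/THF at 0 °C removes only the primary tert-butyldimethylsilyl group to give the hydroxy dione F3, whose C2 CH2OH lies beside C9. Catalytic DBU in CH2Cl2 should then convert its C9 hemiketal alkoxide, by the same C9–C7 scission, directly into the keto lactone F4. LiBH(s-Bu)3 at −78 °C gives the hydroxy lactone F5, and silylation (t-BuMe2SiOSO2CF3, 2,6-lutidine) returns to the route at lactone 38.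

Step 20. Facial selectivity of hydride delivery to the flexible eight-membered ketone may be poor. The fallback corrects the centre by inversion instead of relying on reagent approach. It sets out from keto ester 34: the C8-epimeric alcohol F6 (separated from a mixture, or made on purpose with a small hydride such as NaBH4 if that favours it) undergoes Mitsunobu inversion with 4-nitrobenzoic acid, PPh3 and diisopropyl azodicarboxylate to the inverted 4-nitrobenzoate F7. Brief K2CO3/MeOH methanolysis returns to the route at alcohol 35.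

**Further compounds**

F1 | step 18 | (S)-5-methylcyclohexa-1,3-dien-1-yl trifluoromethanesulfonate | FC(F)(F)S(=O)(=O)OC1=CC=C[C@@H](C)C1
F2 | step 18 | 5-methylbicyclo[4.1.0]hept-2-en-3-yl trifluoromethanesulfonate (ring stereocentres as in 8) | FC(F)(F)S(=O)(=O)OC1=C[C@@H]2C[C@@H]2[C@@H](C)C1
F3 | step 19 | hydroxy dione (32 without the primary tert-butyldimethylsilyl group) | CC(C)(C)[Si](c1ccccc1)(c1ccccc1)OC[C@@H](CCC=C(C)C)[C@@H]1[C@H](CO)[C@H]3[C@@H]2C[C@@H]2[C@@H](C)[C@H](C3=O)C1=O
F4 | step 19 | keto γ-lactone (C8 ketone) | CC(C)(C)[Si](c1ccccc1)(c1ccccc1)OC[C@@H](CCC=C(C)C)[C@@H]1[C@H]2[C@H](C(=O)OC2)[C@@H]3C[C@@H]3[C@@H](C)CC1=O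
F5 | step 19 | hydroxy γ-lactone (free C8 alcohol) | CC(C)(C)[Si](c1ccccc1)(c1ccccc1)OC[C@@H](CCC=C(C)C)[C@@H]1[C@H]2[C@H](C(=O)OC2)[C@@H]3C[C@@H]3[C@@H](C)C[C@@H]1O
F6 | step 20 | C8 epimer of alcohol 35 | CC(C)(C)[Si](c1ccccc1)(c1ccccc1)OC[C@@H](CCC=C(C)C)[C@@H]1[C@H](CO[Si](C)(C)C(C)(C)C)[C@H](C(=O)OC)[C@@H]2C[C@@H]2[C@@H](C)C[C@H]1O
F7 | step 20 | 4-nitrobenzoate of alcohol 35 | CC(C)(C)[Si](c1ccccc1)(c1ccccc1)OC[C@@H](CCC=C(C)C)[C@@H]1[C@H](CO[Si](C)(C)C(C)(C)C)[C@H](C(=O)OC)[C@@H]2C[C@@H]2[C@@H](C)C[C@@H]1OC(=O)c1ccc(cc1)[N+](=O)[O-]
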